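**Strategy.** Everything rests on disconnecting the pyran-4-one C ring at C4–C3 and O1–C2. The formyl carbon of a fully substituted salicylaldehyde (future C4, with C4a, C8a and O1 in place) is joined to the ylide carbon of an aroyl sulfoxonium ylide (future C3, carrying C2 and the B ring), both carbons reacting with reversed polarity: Rh(III), directed by the C8a phenol oxygen, turns the aldehyde C–H into an acyl–metal nucleophile and the ylide into a carbene. The released o-hydroxyaryl 1,3-diketone cyclodehydrates in the same flask. Since only the oxygen next to the C8 methoxy group is free, the 5,7,8 (not 5,6,7) pattern is locked.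

Key step: step 6

Remark on the chemistry: the target has no stereocentre and is achiral, so no step has to set or preserve configuration. Compounds 1 and 5 are assumed to be purchasable.

**Step 1**
Reactants: 1 1,2,3,5-tetramethoxybenzene
Product: 3 2,3,4,6-tetramethoxybenzaldehyde, via iminium chloride 2 (not isolated)
Conditions: POCl3, DMF, 0 → 60 °C; then ice-water
Reagents that add atoms: N,N-dimethylformamide CN(C)C=O; water O; phosphoryl chloride O=P(Cl)(Cl)Cl (chloride of 2 only)
Why: Vilsmeier–Haack formylation; the two free ring positions of the symmetric, very electron-rich arene 1 are equivalent, so a single aldehyde should result after hydrolysis of iminium salt 2.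

**Step 2**
Reactants: 3 2,3,4,6-tetramethoxybenzaldehyde
Product: 4 2-hydroxy-3,4,6-trimethoxybenzaldehyde
Conditions: BCl3 (1.1 equiv), CH2Cl2, −78 → −20 °C; then aq. HCl
Reagents that add atoms: none
Why: Chelation-controlled ortho-demethylation of an aryl aldehyde by BCl3; the C2 methoxy group, twisted out of the ring plane by the C3 methoxy group and therefore the more Lewis-basic, should be cleaved in preference to the conjugated C6 methoxy group, as in the analogous 2,3,4,6-tetramethoxyphenyl ketones.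

**Step 3**
Reactants: 5 4-hydroxy-2,3-dimethoxybenzaldehyde
Product: 6 4-(benzyloxy)-2,3-dimethoxybenzaldehyde
Conditions: BnBr, K2CO3, DMF, 60 °C
Reagents that add atoms: benzyl bromide BrCc1ccccc1
Why: Williamson ether synthesis on the acidic para-formyl phenol, which masks the future 4'-OH for the acylation and annulation steps.

**Step 4**
Reactants: 6 4-(benzyloxy)-2,3-dimethoxybenzaldehyde
Product: 7 4-(benzyloxy)-2,3-dimethoxybenzoic acid
Conditions: NaClO2, NaH2PO4, 2-methyl-2-butene, t-BuOH/H2O, rt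
Reagents that add atoms: sodium chlorite [Na+].[O-]Cl=O
Why: Pinnick oxidation; chlorite avoids the Dakin-type aryl migration that peracids would cause with this para-alkoxybenzaldehyde, and the alkene traps HOCl before it can chlorinate the ring.

**Step 5**
Reactants: 7 4-(benzyloxy)-2,3-dimethoxybenzoic acid
Product: 9 1-[4-(benzyloxy)-2,3-dimethoxyphenyl]-2-[dimethyl(oxo)-λ6-sulfanylidene]ethan-1-one, via acid chloride 8 (not isolated)
Conditions: (COCl)2, cat. DMF, CH2Cl2, 0 °C → rt, evaporate; then Me3S(O)I (3 equiv), KOtBu (3 equiv), THF, reflux, then add 8 at 0 °C → rt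
Reagents that add atoms: trimethylsulfoxonium iodide C[S+](C)(C)=O.[I-]; oxalyl chloride O=C(Cl)C(=O)Cl (chlorine of 8 only)
Why: C-acylation of dimethylsulfoxonium methylide (Corey–Chaykovsky reagent) by an aroyl chloride, in which a second equivalent of methylide deprotonates the β-keto sulfoxonium salt to the stabilised ylide.

**Step 6**
Reactants: 4 2-hydroxy-3,4,6-trimethoxybenzaldehyde; 9 1-[4-(benzyloxy)-2,3-dimethoxyphenyl]-2-[dimethyl(oxo)-λ6-sulfanylidene]ethan-1-one
Product: 11 2-[4-(benzyloxy)-2,3-dimethoxyphenyl]-5,7,8-trimethoxy-4H-chromen-4-one, via 1,3-diketone 10 (not isolated)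
Conditions: [Cp*RhCl2]2 (5 mol %), AgSbF6 (20 mol %), NaOAc (0.5 equiv), AcOH (2 equiv), DCE, 100 °C; then p-TsOH·H2O (cat.), 80 °C
Reagents that add atoms: none
Why: Acetate-assisted binding of the C2 phenoxide of 4 to Cp*Rh(III) is followed by cleavage of the adjacent formyl C–H bond (concerted metalation–deprotonation) to a five-membered acyl-rhodacycle; ylide 9 then coordinates through carbon, loses DMSO to form a rhodium carbene, and 1,1-migratory insertion of the acyl group forms the C4–C3 bond before protodemetalation releases diketone 10. The closest known reaction type is the Rh(III)-catalysed aldehydic C–H activation/annulation of salicylaldehydes with sulfoxonium ylides, which gives 2-substituted chromones. The pyranone ring then closes by 6-exo-trig attack of the phenol oxygen on the aroyl carbonyl carbon (C2), and acid-promoted loss of water from the hemiketal forms O1–C2 and the C2=C3 double bond. No stereocentre is created. The step needs selectivity for the formyl C–H over aryl C–H bonds, which is secured because the ring of 4 has no hydrogen ortho to the directing phenoxide and the chelate places only the formyl hydrogen at rhodium. It also needs a single direction of ring closure, which is secured because the C6 oxygen of 4 is a methyl ether, so only the oxygen next to the C3 methoxy group can become O1.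

**Step 7**
Reactants: 11 2-[4-(benzyloxy)-2,3-dimethoxyphenyl]-5,7,8-trimethoxy-4H-chromen-4-one
Product: 12 5,4'-dihydroxy-7,8,2',3'-tetramethoxyflavone
Conditions: BCl3 (6 equiv), pentamethylbenzene (3 equiv), CH2Cl2, −78 → 0 °C; then MeOH, 1 M HCl
Reagents that add atoms: none
Why: Lewis-acid ether cleavage; BCl3 with pentamethylbenzene as cation scavenger should remove the aryl benzyl ether, and boron chelated between C4=O and the peri C5 methoxy group should cleave only that methyl ether, leaving the unchelated 7-, 8-, 2'- and 3'-methoxy groups intact at or below 0 °C.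

**Compound list**
1 | 1,2,3,5-tetramethoxybenzene | COc1cc(OC)c(OC)c(OC)c1 | starting material
2 | N,N-dimethyl-(2,3,4,6-tetramethoxyphenyl)methaniminium chloride | C[N+](C)=Cc1c(OC)cc(OC)c(OC)c1OC.[Cl-] | intermediate
3 | 2,3,4,6-tetramethoxybenzaldehyde | COc1cc(OC)c(C=O)c(OC)c1OC | intermediate
4 | 2-hydroxy-3,4,6-trimethoxybenzaldehyde | COc1cc(OC)c(C=O)c(O)c1OC | intermediate
5 | 4-hydroxy-2,3-dimethoxybenzaldehyde | COc1c(O)ccc(C=O)c1OC | starting material
6 | 4-(benzyloxy)-2,3-dimethoxybenzaldehyde | COc1c(OCc2ccccc2)ccc(C=O)c1OC | intermediate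
7 | 4-(benzyloxy)-2,3-dimethoxybenzoic acid | COc1c(OCc2ccccc2)ccc(C(=O)O)c1OC | intermediate
8 | 4-(benzyloxy)-2,3-dimethoxybenzoyl chloride | COc1c(OCc2ccccc2)ccc(C(=O)Cl)c1OC | intermediate
9 | 1-[4-(benzyloxy)-2,3-dimethoxyphenyl]-2-[dimethyl(oxo)-λ6-sulfanylidene]ethan-1-one | COc1c(OCc2ccccc2)ccc(C(=O)C=S(C)(C)=O)c1OC | intermediate
10 | 1-[4-(benzyloxy)-2,3-dimethoxyphenyl]-3-(2-hydroxy-3,4,6-trimethoxyphenyl)propane-1,3-dione | COc1cc(OC)c(C(=O)CC(=O)c2ccc(OCc3ccccc3)c(OC)c2OC)c(O)c1OC | intermediate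
11 | 2-[4-(benzyloxy)-2,3-dimethoxyphenyl]-5,7,8-trimethoxy-4H-chromen-4-one | COc1cc(OC)c2c(=O)cc(-c3ccc(OCc4ccccc4)c(OC)c3OC)oc2c1OC | intermediate
12 | 5,4'-dihydroxy-7,8,2',3'-tetramethoxyflavone [5-hydroxy-2-(4-hydroxy-2,3-dimethoxyphenyl)-7,8-dimethoxy-4H-chromen-4-one] | COc1cc(O)c2c(=O)cc(-c3ccc(O)c(OC)c3OC)oc2c1OC | target

**Summary**
Total step count: 7. Longest linear sequence: 5 steps (steps 3, 4, 5, 6, 7, from compound 5).

**Steps most likely to fail, with fallbacks**

1. Step 6. The formyl C–H metalation may be slow at the doubly ortho-substituted, electron-rich aldehyde, and the ylide may be consumed by rhodation of its own aryl ring and self-annulation. The fallback sets out from 4 and 6 and comes back at 11, building the pyranone through an ynone. Aldehyde 6 is homologated with dimethyl (1-diazo-2-oxopropyl)phosphonate (K2CO3, MeOH, rt) to 1-(benzyloxy)-4-ethynyl-2,3-dimethoxybenzene F1. Its lithium acetylide (n-BuLi, THF, −78 °C, excess) is added to the lithium phenoxide of 4 to give racemic 3-[4-(benzyloxy)-2,3-dimethoxyphenyl]-1-(2-hydroxy-3,4,6-trimethoxyphenyl)prop-2-yn-1-ol F2. MnO2 (CH2Cl2, rt) should oxidise this to 3-[4-(benzyloxy)-2,3-dimethoxyphenyl]-1-(2-hydroxy-3,4,6-trimethoxyphenyl)prop-2-yn-1-one F3. Et2NH (DMF, 60 °C) then promotes 6-endo-dig oxa-Michael closure through the enaminone and returns to 11.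

2. Step 2. The two ortho methoxy groups of 3 may not be differentiated (a mixture of 4 with its 6-hydroxy isomer, or double cleavage), which would carry the 5,6,7 pattern forward. The fallback sets out from ylide 9 and comes back at target 12, introducing the C8 oxygen last, para to a chelated 5-OH.
   - Commercial 2-hydroxy-4,6-dimethoxybenzaldehyde F4 is annulated with 9 under the step 6 conditions, through 1-[4-(benzyloxy)-2,3-dimethoxyphenyl]-3-(2-hydroxy-4,6-dimethoxyphenyl)propane-1,3-dione F5, to 2-[4-(benzyloxy)-2,3-dimethoxyphenyl]-5,7-dimethoxy-4H-chromen-4-one F6.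
   - MgI2·OEt2 (THF, 50 °C) should cleave only the chelated 5-OMe to give 2-[4-(benzyloxy)-2,3-dimethoxyphenyl]-5-hydroxy-7-methoxy-4H-chromen-4-one F7.
   - Elbs persulfate oxidation (K2S2O8, aq. KOH/pyridine, 0 °C → rt) hydroxylates para to the 5-phenoxide, at C8 only, through potassium 2-[4-(benzyloxy)-2,3-dimethoxyphenyl]-5-hydroxy-7-methoxy-4-oxo-4H-chromen-8-yl sulfate F8. Brief warming with aq. HCl/Na2SO3 hydrolyses this to 2-[4-(benzyloxy)-2,3-dimethoxyphenyl]-5,8-dihydroxy-7-methoxy-4H-chromen-4-one F9.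
   - Me2SO4 (1 equiv), K2CO3, acetone should methylate the free 8-OH and leave the hydrogen-bonded 5-OH, giving 2-[4-(benzyloxy)-2,3-dimethoxyphenyl]-5-hydroxy-7,8-dimethoxy-4H-chromen-4-one F10.
   - Hydrogenolysis (H2, Pd/C, EtOAc/THF) gives 12.

3. Step 7. The one-pot Lewis-acid deprotection may over-cleave the vicinal methyl ethers (3'-OMe next to the freed 4'-O–boron, or 8-OMe), or the benzyl cation may alkylate the electron-rich rings despite the scavenger. The fallback sets out from 11 and comes back at 12, removing the two groups in separate orthogonal operations. Neutral hydrogenolysis (H2, Pd/C, EtOAc/THF, rt) gives 2-(4-hydroxy-2,3-dimethoxyphenyl)-5,7,8-trimethoxy-4H-chromen-4-one F11. Chelation-specific demethylation of the peri 5-OMe with MgI2·OEt2 (THF, 50 °C) then gives 12.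

**Further compounds**
F1 | step 6 | 1-(benzyloxy)-4-ethynyl-2,3-dimethoxybenzene | COc1c(OCc2ccccc2)ccc(C#C)c1OC
F2 | step 6 | 3-[4-(benzyloxy)-2,3-dimethoxyphenyl]-1-(2-hydroxy-3,4,6-trimethoxyphenyl)prop-2-yn-1-ol (racemic) | COc1cc(OC)c(C(O)C#Cc2ccc(OCc3ccccc3)c(OC)c2OC)c(O)c1OC
F3 | step 6 | 3-[4-(benzyloxy)-2,3-dimethoxyphenyl]-1-(2-hydroxy-3,4,6-trimethoxyphenyl)prop-2-yn-1-one | COc1cc(OC)c(C(=O)C#Cc2ccc(OCc3ccccc3)c(OC)c2OC)c(O)c1OC
F4 | step 2 | 2-hydroxy-4,6-dimethoxybenzaldehyde | COc1cc(O)c(C=O)c(OC)c1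
F5 | step 2 | 1-[4-(benzyloxy)-2,3-dimethoxyphenyl]-3-(2-hydroxy-4,6-dimethoxyphenyl)propane-1,3-dione | COc1cc(O)c(C(=O)CC(=O)c2ccc(OCc3ccccc3)c(OC)c2OC)c(OC)c1
F6 | step 2 | 2-[4-(benzyloxy)-2,3-dimethoxyphenyl]-5,7-dimethoxy-4H-chromen-4-one | COc1cc(OC)c2c(=O)cc(-c3ccc(OCc4ccccc4)c(OC)c3OC)oc2c1
F7 | step 2 | 2-[4-(benzyloxy)-2,3-dimethoxyphenyl]-5-hydroxy-7-methoxy-4H-chromen-4-one | COc1cc(O)c2c(=O)cc(-c3ccc(OCc4ccccc4)c(OC)c3OC)oc2c1
F8 | step 2 | potassium 2-[4-(benzyloxy)-2,3-dimethoxyphenyl]-5-hydroxy-7-methoxy-4-oxo-4H-chromen-8-yl sulfate | COc1cc(O)c2c(=O)cc(-c3ccc(OCc4ccccc4)c(OC)c3OC)oc2c1OS(=O)(=O)[O-].[K+]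
F9 | step 2 | 2-[4-(benzyloxy)-2,3-dimethoxyphenyl]-5,8-dihydroxy-7-methoxy-4H-chromen-4-one | COc1cc(O)c2c(=O)cc(-c3ccc(OCc4ccccc4)c(OC)c3OC)oc2c1O
F10 | step 2 | 2-[4-(benzyloxy)-2,3-dimethoxyphenyl]-5-hydroxy-7,8-dimethoxy-4H-chromen-4-one | COc1cc(O)c2c(=O)cc(-c3ccc(OCc4ccccc4)c(OC)c3OC)oc2c1OC
F11 | step 7 | 2-(4-hydroxy-2,3-dimethoxyphenyl)-5,7,8-trimethoxy-4H-chromen-4-one | COc1cc(OC)c2c(=O)cc(-c3ccc(O)c(OC)c3OC)oc2c1OC
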